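A small charge of substrate, 0.014 M, meets reagent at 105% of it in the north flask, and this budget is what the products share.

- north: substrate 0.014 M; reagent 0.0147 M; the very flask that is asked about, followed so far
- flask: substrate 0.014 M; reagent 0.0147 M; time 2.0 d

north run (percent of the substrate charged)

| time / h | substrate / % | mono adduct / % | bis adduct / % |
|---|---|---|---|
| 1.00 | 18.5 | 34.3 | 6.5 |
| 2.00 | 9.2 | 27.8 | 6.5 |
| 2.50 | 8.0 | 25.2 | 5.3 |
| 4.00 | 2.6 | 21.4 | 8.6 |
| 6.00 | 1.9 | 21.6 | 7.2 |
| 10.0 | 0.4 | 21.5 | 7.5 |
| 15.0 | 0 | 20.0 | 7.5 |

(standard deviation of a reading: 1 percentage point)

- percentages count the substrate that a species holds: one side product counts as two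
- what may be going on: substrate + reagent -> mono adduct; reagent + mono adduct -> bis adduct; reagent + bis adduct -> triple product; substrate + mono adduct -> side product; 2 reagent -> homo dimer

1. substrate at 2.0 d, in percent of the substrate charged
2. mono adduct at 2.0 d, in percent of the substrate charged
3. bis adduct at 2.0 d, in percent of the substrate charged
4. triple product at 2.0 d, in percent of the substrate charged

Per substrate held, side product takes 0.5 reagent, and against that toll mono adduct costs 0.5 extra, bis adduct 1.50 and triple product 2.50. Triple product is unread, so the north flask needs a bracket. From above stands the reagent cap: reagent left after the side-product toll on the whole substrate and the extras of mono adduct and bis adduct, divided by the triple product's extra, with homo dimer taking none. The 15.0 h readings give 13.5%. From below the balance allows zero, the surplus going to homo dimer.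

My tightening compares rates at one moment: triple product forms against bis adduct as c(bis adduct)/c(mono adduct) times the selectivity factor of the third addition over the second, and reagent cancels. As read in the north run, that ratio goes from 0.190 at 1.00 h to 0.375 at 15.0 h. With a factor of one, triple product reckons to under 4.50%, but the factor is unread, so this is a guess and no bound. The forecast, judging that “The flask has effectively stopped”, gives substrate 0%, mono adduct 20.5%, bis adduct 7.5% and triple product 3%, from 0.5% to 9%; that value stands below my guess and the cap.

    substrate + reagent → mono adduct (k = 0.0820 /M/s)
    reagent + mono adduct → bis adduct (k = 0.0190 /M/s)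
    reagent + bis adduct → triple product (k = 0.0430 /M/s)
    substrate + mono adduct → side product (k = 0.0350 /M/s)
    2 reagent → homo dimer (k = 0.0240 /M/s)

The north flask gives substrate 0%, mono adduct 18.6%, bis adduct 6.66% and triple product 2.59% at 2.0 d. Homo dimer stands at 0.00205 M, with reagent at 0% of its charge. The cap of the north flask now reckons to 14.3%, and the distance down to triple product reckons to 0.00205 M of homo dimer. With 0.0056 M of substrate and the same reagent charge, the reagent balance of the neighbour flask reckons to 68.4% against triple product 13.8%, a distance reckoning to 0.00382 M of homo dimer, and that neighbour flask holds 0.00382 M.

The readings were computed with constants of no real substance.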